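The route rests on closing ring B (C5–C6–C7–C8–C9–C10, labdane numbering) by a catalytic asymmetric Diels–Alder reaction that forms C5–C10 and C8–C9 in one operation from two acyclic partners: a 2-silyloxy diene nitrile (C3–C8, C17–C19) and the (E)-2-methyl-2-enal made from (S)-citronellol (C1, C9–C16, C20). The (E) geometry of the enal is translated stereospecifically into the cis C20/C11 relation at quaternary C10 and C9, and the catalyst fixes their absolute sense. C5 and C8 are then flattened, so endo and exo adducts converge; C2, C3 and C5 are relayed from C10 by a pinacol closure of ring A and a dissolving-metal diene reduction.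

Key step: step 6

Remark: labdane numbering (C1–C20) is used for all compounds, and the oxazaborolidine enantiomer of step 6 is assumed to be the one that exposes the Cα-Re/Cβ-Si face of enal 4 (written as (S)); if the sense were opposite, the (R) catalyst would be used.

Step 1
Reactants: 1 (S)-citronellol
Product: 2 (S)-citronellyl benzyl ether
Conditions: NaH, BnBr, Bu4NI (cat.), THF, 0 °C → rt
Reagents that add atoms: benzyl bromide, BrCc1ccccc1
Why: Williamson ether synthesis protects the primary alcohol as a benzyl ether that should survive Lewis acid, ylide, amide base, iBu2AlH and SmI2 and falls off in the dissolving-metal step 13, while the bought C13 stereocentre is not touched.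

Step 2
Reactants: 2 (S)-citronellyl benzyl ether
Product: 4 (2E,6S)-8-(benzyloxy)-2,6-dimethyloct-2-enal, via allylic alcohol 3 (not isolated)
Conditions: SeO2 (cat.), t-BuOOH, salicylic acid (cat.), CH2Cl2, rt; then MnO2, CH2Cl2, rt
Reagents that add atoms: tert-butyl hydroperoxide, CC(C)(C)OO (oxygen atom, passed on through SeO2, O=[Se]=O)
Why: Riley oxidation (ene reaction followed by [2,3]-sigmatropic shift) should functionalise only the methyl group trans to the chain of the trisubstituted alkene, and MnO2 then oxidises the allylic alcohol, so the (E)-enal results in which the future C20 methyl is cis to C11.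

Step 3
Reactants: 5 isobutyronitrile
Product: 6 2,2-dimethyl-3-oxopropanenitrile
Conditions: LiN(iPr)2, THF, −78 °C; then HCO2Et, −78 °C; AcOH quench at −78 °C
Reagents that add atoms: ethyl formate, CCOC=O
Why: Claisen-type C-formylation of the nitrile-stabilised carbanion should give an aldehyde that has no α-hydrogen and therefore cannot enolise or condense with itself.

Step 4
Reactants: 6 2,2-dimethyl-3-oxopropanenitrile; 7 diethyl (2-oxobutyl)phosphonate
Product: 8 (3E)-2,2-dimethyl-5-oxohept-3-enenitrile
Conditions: LiCl, iPr2NEt, MeCN, rt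
Reagents that add atoms: none
Why: Horner–Wadsworth–Emmons olefination of the non-enolisable aldehyde with the β-ketophosphonate under mild base should give the (E)-enone, which carries C3–C8 and C17–C19.

Step 5
Reactants: 8 (3E)-2,2-dimethyl-5-oxohept-3-enenitrile
Product: 9 (3E,5Z)-5-(tert-butyldimethylsilyloxy)-2,2-dimethylhepta-3,5-dienenitrile
Conditions: TBSOTf, Et3N, CH2Cl2, 0 °C
Reagents that add atoms: tert-butyldimethylsilyl trifluoromethanesulfonate, CC(C)(C)[Si](C)(C)OS(=O)(=O)C(F)(F)F
Why: Soft enolisation (silyl enol ether formation) can occur only at the ethyl group because C4 is quaternary, and the (Z)-enol ether, which keeps the C8 methyl away from the vinyl group (allylic 1,3-strain), should dominate and gives a diene that can reach the s-cis form.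

Step 6
Reactants: 9 (3E,5Z)-5-(tert-butyldimethylsilyloxy)-2,2-dimethylhepta-3,5-dienenitrile; 4 (2E,6S)-8-(benzyloxy)-2,6-dimethyloct-2-enal
Product: 10 ring B cycloadduct (silyl enol ether aldehyde)
Conditions: (S)-1-(2-methylphenyl)-3,3-diphenyltetrahydro-1H,3H-pyrrolo[1,2-c][1,3,2]oxazaborole (20 mol%), HN(SO2CF3)2 (18 mol%), CH2Cl2, −78 → −20 °C
Reagents that add atoms: none
Why: The protonated oxazaborolidine binds the formyl oxygen of 4 and lowers its LUMO, the enol-silane terminus C8 of 9 bonds to the β-carbon C9 and the other diene terminus C5 closes onto the α-carbon C10 in one asynchronous but concerted [4+2] event; the closest known reaction type is the chiral oxazaborolidinium-catalysed Diels–Alder reaction of 2-silyloxy-1,3-dienes with 2-substituted enals. Ring B (C5–C6–C7–C8–C9–C10) is closed by a six-membered suprafacial cycloaddition that makes C5–C10 and C8–C9 together. Since both bonds form on one face of the (E)-enal, C20 and C11 must end up cis on C10 and C9 (stereospecific transfer of alkene geometry), and the catalyst, by shielding one enal face so that the diene adds to the Cα-Re/Cβ-Si face, controls the absolute configuration of the quaternary C10 and of C9 independently of the remote C13. The step needs regioselectivity (the 2-silyloxy group makes C8 the nucleophilic terminus and places the C7 oxygen para to the formyl-bearing C10), conjugate over 1,2-attack at the aldehyde (favoured by the cationic boron catalyst, which activates the enal as a dienophile) and facial selectivity (catalyst); it needs neither endo/exo nor C8 control, because C5 and C8 become sp2 in steps 7 and 9 and all such diastereomers converge. The steric load at C5 (next to quaternary C4) and at C10 is the main risk and is the reason for the strongly activating cationic catalyst.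

Step 7
Reactants: 10 ring B cycloadduct (silyl enol ether aldehyde)
Product: 11 C5=C6 enone aldehyde
Conditions: Pd(OAc)2 (1.1 equiv), MeCN, rt → 40 °C
Reagents that add atoms: none
Why: Saegusa–Ito oxidation converts the regiodefined silyl enol ether into an oxa-π-allyl complex of divalent palladium at C6, and β-hydride elimination of H5 should give the C5=C6 enone, which removes the C5 stereocentre.

Step 8
Reactants: 11 C5=C6 enone aldehyde
Product: 12 methyl enol ether enone
Conditions: Ph3P(CH2OMe)Cl, KN(SiMe3)2, THF, 0 °C; then 11, −78 → 0 °C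
Reagents that add atoms: (methoxymethyl)triphenylphosphonium chloride, COC[P+](c1ccccc1)(c1ccccc1)c1ccccc1.[Cl-]
Why: Wittig methoxymethylenation should take the aldehyde in preference to the hindered conjugated ketone and adds C2 at the aldehyde oxidation level while C1 becomes a future CH2; no stereocentre is formed (the E/Z mixture is of no consequence).

Step 9
Reactants: 12 methyl enol ether enone
Product: 13 dienyl triflate
Conditions: KN(SiMe3)2, THF, −78 °C; then PhN(SO2CF3)2, −78 → 0 °C
Reagents that add atoms: N-phenylbis(trifluoromethanesulfonimide), O=S(=O)(N(c1ccccc1)S(=O)(=O)C(F)(F)F)C(F)(F)F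
Why: The enone can be deprotonated only at C8 because both γ-carbons (C4, C10) are quaternary, so O-triflation of the cross-conjugated dienolate (enol triflate formation) should give the C7 triflate with C7=C8 and C5=C6 regiospecifically and removes the C8 stereocentre.

Step 10
Reactants: 13 dienyl triflate
Product: 14 C5=C6–C7=C8 diene
Conditions: Pd(OAc)2 (cat.), PPh3, Bu3N, HCO2H, DMF, 60 °C
Reagents that add atoms: none
Why: Oxidative addition of zerovalent palladium to the triflate, formate exchange, loss of CO2 and reductive elimination (palladium-catalysed formate reduction of a vinyl triflate) should replace the triflate by hydrogen and leave the homoannular diene with the C17 methyl on C8.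

Step 11
Reactants: 14 C5=C6–C7=C8 diene
Product: 16 dialdehyde, via aluminated aldimine 15 (not isolated)
Conditions: iBu2AlH, toluene, −78 °C; then 1 M HCl, THF, 0 °C; crude product used at once
Reagents that add atoms: water, O
Why: One hydride adds to the hindered nitrile (nitrile half-reduction), and the mild acidic work-up hydrolyses both the aldimine (C3 aldehyde) and the methyl enol ether (C2 aldehyde, C1 now CH2) without touching the stereocentres.

Step 12
Reactants: 16 dialdehyde
Product: 17 (2S,3R,9R,10S,13S)-15-(benzyloxy)labda-5,7-diene-2,3-diol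
Conditions: SmI2 (2.5 equiv), t-BuOH, THF, −78 °C → rt; aqueous work-up
Reagents that add atoms: none
Why: Intramolecular pinacol coupling through a samarium-bridged diketyl should close ring A (C2–C3 bond) as the cis-diol, and since an axial oxygen on C2 would be syn-axial to both the C20 methyl and the axial C4 methyl, the C2 oxygen is expected equatorial and the C3 oxygen axial on the face opposite C20, so both centres are set from C10 by substrate control.

Step 13
Reactants: 17 (2S,3R,9R,10S,13S)-15-(benzyloxy)labda-5,7-diene-2,3-diol
Product: 18 (2S,3R,5S,9R,10S,13S)-labd-7-ene-2,3,15-triol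
Conditions: Li, NH3(l), THF, −78 → −33 °C; then NH4Cl
Reagents that add atoms: none
Why: Birch-type dissolving-metal reduction of the homoannular diene should add hydrogen to C5 and C6 and leave the C7=C8 bond, as is known for steroidal 5,7-dienes, with protonation of C5 on the axial face anti to the C20 methyl (trans ring fusion), and the benzyl ether is cleaved in the same flask.

Step 14
Reactants: 18 (2S,3R,5S,9R,10S,13S)-labd-7-ene-2,3,15-triol
Product: 19 CNP0144124.1
Conditions: Ac2O (2.2 equiv), pyridine, CH2Cl2, 0 °C
Reagents that add atoms: acetic anhydride, CC(=O)OC(C)=O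
Why: Acylation should take the primary C15 hydroxyl and the equatorial C2 hydroxyl, while the axial C3 hydroxyl next to the C4 gem-dimethyl group is too hindered to react under these mild conditions.

Compound list

1 | (S)-citronellol, (3S)-3,7-dimethyloct-6-en-1-ol | OCC[C@@H](C)CCC=C(C)C | starting material
2 | (S)-citronellyl benzyl ether | c1ccccc1COCC[C@@H](C)CCC=C(C)C | intermediate
3 | (2E,6S)-8-(benzyloxy)-2,6-dimethyloct-2-en-1-ol | c1ccccc1COCC[C@@H](C)CC/C=C(\C)CO | intermediate
4 | (2E,6S)-8-(benzyloxy)-2,6-dimethyloct-2-enal | c1ccccc1COCC[C@@H](C)CC/C=C(\C)C=O | intermediate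
5 | isobutyronitrile | CC(C)C#N | starting material
6 | 2,2-dimethyl-3-oxopropanenitrile | CC(C)(C=O)C#N | intermediate
7 | diethyl (2-oxobutyl)phosphonate | CCC(=O)CP(=O)(OCC)OCC | starting material
8 | (3E)-2,2-dimethyl-5-oxohept-3-enenitrile | CCC(=O)/C=C/C(C)(C)C#N | intermediate
9 | (3E,5Z)-5-(tert-butyldimethylsilyloxy)-2,2-dimethylhepta-3,5-dienenitrile | C/C=C(O[Si](C)(C)C(C)(C)C)/C=C/C(C)(C)C#N | intermediate
10 | 2-{(1S,4R,5R,6S)-5-[(3S)-5-(benzyloxy)-3-methylpentyl]-3-(tert-butyldimethylsilyloxy)-6-formyl-4,6-dimethylcyclohex-2-en-1-yl}-2-methylpropanenitrile; drawn as the endo adduct, formyl trans to the pentyl chain and cis to the C4 methyl and the cyanopropyl group | c1ccccc1COCC[C@@H](C)CC[C@@H]1[C@@H](C)C(O[Si](C)(C)C(C)(C)C)=C[C@@H](C(C)(C)C#N)[C@@]1(C)C=O | intermediate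
11 | 2-{(4R,5R,6S)-5-[(3S)-5-(benzyloxy)-3-methylpentyl]-6-formyl-4,6-dimethyl-3-oxocyclohex-1-en-1-yl}-2-methylpropanenitrile | c1ccccc1COCC[C@@H](C)CC[C@@H]1[C@@H](C)C(=O)C=C(C(C)(C)C#N)[C@@]1(C)C=O | intermediate
12 | 2-{5-[(3S)-5-(benzyloxy)-3-methylpentyl]-6-(2-methoxyethenyl)-4,6-dimethyl-3-oxocyclohex-1-en-1-yl}-2-methylpropanenitrile; ring configuration as in 11, enol ether as E/Z mixture | c1ccccc1COCC[C@@H](C)CC[C@@H]1[C@@H](C)C(=O)C=C(C(C)(C)C#N)[C@@]1(C)C=COC | intermediate
13 | 3-[(3S)-5-(benzyloxy)-3-methylpentyl]-5-(2-cyanopropan-2-yl)-4-(2-methoxyethenyl)-2,4-dimethylcyclohexa-1,5-dien-1-yl trifluoromethanesulfonate; C9 and C10 (labdane numbering) as in 11 | c1ccccc1COCC[C@@H](C)CC[C@@H]1C(C)=C(OS(=O)(=O)C(F)(F)F)C=C(C(C)(C)C#N)[C@@]1(C)C=COC | intermediate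
14 | 2-{5-[(3S)-5-(benzyloxy)-3-methylpentyl]-6-(2-methoxyethenyl)-4,6-dimethylcyclohexa-1,3-dien-1-yl}-2-methylpropanenitrile; C9 and C10 as in 11 | c1ccccc1COCC[C@@H](C)CC[C@@H]1C(C)=CC=C(C(C)(C)C#N)[C@@]1(C)C=COC | intermediate
15 | N-(diisobutylaluminio)aldimine formed from the nitrile of 14 | c1ccccc1COCC[C@@H](C)CC[C@@H]1C(C)=CC=C(C(C)(C)C=N[Al](CC(C)C)CC(C)C)[C@@]1(C)C=COC | intermediate
16 | 2-{5-[(3S)-5-(benzyloxy)-3-methylpentyl]-4,6-dimethyl-6-(2-oxoethyl)cyclohexa-1,3-dien-1-yl}-2-methylpropanal; C9 and C10 as in 11 | c1ccccc1COCC[C@@H](C)CC[C@@H]1C(C)=CC=C(C(C)(C)C=O)[C@@]1(C)CC=O | intermediate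
17 | (2S,3R,9R,10S,13S)-15-(benzyloxy)labda-5,7-diene-2,3-diol | c1ccccc1COCC[C@@H](C)CC[C@@H]1C(C)=CC=C2C(C)(C)[C@@H](O)[C@@H](O)C[C@@]12C | intermediate
18 | (2S,3R,5S,9R,10S,13S)-labd-7-ene-2,3,15-triol | OCC[C@@H](C)CC[C@@H]1C(C)=CC[C@@H]2C(C)(C)[C@@H](O)[C@@H](O)C[C@@]12C | intermediate
19 | CNP0144124.1, (2S,3R,5S,9R,10S,13S)-3-hydroxylabd-7-ene-2,15-diyl diacetate | CC(=O)OCC[C@@H](C)CC[C@@H]1C(C)=CC[C@@H]2C(C)(C)[C@@H](O)[C@@H](OC(C)=O)C[C@@]12C | target

Total steps: 14. Longest linear sequence: 12 steps (steps 3–14, from isobutyronitrile; 11 steps from (S)-citronellol).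

Steps most likely to fail

Step 6. The second bond (C5–C10) may close slowly because both carbons are congested, the aldehyde may suffer 1,2-attack, or the two enal faces may be poorly distinguished. The fallback sets out from 4 and 9 and closes the ring stepwise. Under the same chiral oxazaborolidinium, quenched cold, the reaction is expected to stop after the first bond as the open-chain Mukaiyama–Michael adduct, enol silane enone F1, with C9 set by the catalyst. TiCl4 in CH2Cl2 at −78 °C then closes ring B by an intramolecular Mukaiyama–Michael addition of C10 to C5 (chair with the C9 chain and the C10=C1 bond equatorial) to give keto aldehyde F2. Kinetic enol silylation at C6 (lithium 2,2,6,6-tetramethylpiperidide, LiNC9H18, with TBSCl present, THF, −78 °C) comes back to the route at 10, whose C5 and C8 epimers converge in steps 7 and 9.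

Step 12 (together with the aldehyde release of step 11). The dialdehyde may cyclise by an aldol reaction before it is coupled, or the ketyl coupling may show poor cis or facial selectivity. The fallback sets out from 14. Mild acid (0.5 M HCl, THF, 0 °C) hydrolyses only the enol ether to aldehyde nitrile F3. SmI2 (THF, visible-light irradiation) then adds the C2 ketyl to the nitrile carbon C3 and, after hydrolysis of the ketimine, gives α-ketol F4, in which the C2 hydroxyl can equilibrate to the equatorial position. LiBH(s-Bu)3 (THF, −78 °C) reduces the C3 ketone from the equatorial side to the axial alcohol, and the route is rejoined at 17.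

Step 13. Protonation of the diene radical anion may take place at C8 instead of C5 (leaving the C5=C6 or C6=C7 alkene) or on the wrong face of C5. The fallback sets out from 17. Hydrogen with [Ir(cod)(PCy3)(py)]PF6 in CH2Cl2 is delivered by the axial C3 hydroxyl, which is homoallylic to C5=C6, to the face of that bond anti to C20 only, giving benzyl ether F5 with the trans ring fusion and the C7=C8 bond intact. Lithium naphthalenide (LiC10H8, THF, −25 °C) then removes the benzyl group, and the route is rejoined at 18.

Further compounds
F1 | step 6 | open-chain Mukaiyama–Michael adduct: (E)-enone carrying the (E)-tert-butyldimethylsilyl enol ether of the C1 aldehyde, C8 epimer mixture | c1ccccc1COCC[C@@H](C)CC[C@@H](/C(C)=C/O[Si](C)(C)C(C)(C)C)C(C)C(=O)/C=C/C(C)(C)C#N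
F2 | step 6 | 2-{5-[(3S)-5-(benzyloxy)-3-methylpentyl]-6-formyl-4,6-dimethyl-3-oxocyclohexyl}-2-methylpropanenitrile, C9 and C10 as in 10, C5 and C8 epimer mixture | c1ccccc1COCC[C@@H](C)CC[C@@H]1C(C)C(=O)CC(C(C)(C)C#N)[C@@]1(C)C=O
F3 | step 12 | 2-{5-[(3S)-5-(benzyloxy)-3-methylpentyl]-4,6-dimethyl-6-(2-oxoethyl)cyclohexa-1,3-dien-1-yl}-2-methylpropanenitrile | c1ccccc1COCC[C@@H](C)CC[C@@H]1C(C)=CC=C(C(C)(C)C#N)[C@@]1(C)CC=O
F4 | step 12 | (2S,9R,10S,13S)-15-(benzyloxy)-2-hydroxylabda-5,7-dien-3-one | c1ccccc1COCC[C@@H](C)CC[C@@H]1C(C)=CC=C2C(C)(C)C(=O)[C@@H](O)C[C@@]12C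
F5 | step 13 | (2S,3R,5S,9R,10S,13S)-15-(benzyloxy)labd-7-ene-2,3-diol | c1ccccc1COCC[C@@H](C)CC[C@@H]1C(C)=CC[C@@H]2C(C)(C)[C@@H](O)[C@@H](O)C[C@@]12C
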